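**Strategy.** Everything rests on inserting C4 of the pyran ring (O1, C2, C3, C4, C4a, C8a) into the aryl–carbonyl bond of a benzofuran-3(2H)-one whose quaternary C2 already carries O1, the methyl group and the side chain. In one operation, Lewis-acid-promoted homologation with trimethylsilyldiazomethane makes C3–C4 and C4–C4a and enlarges the furanone to a chroman-3-one, leaving C2 untouched. As C2 has no hydrogen, the derived alcohol can lose water only across C3–C4, which delivers the 2H-chromene. The precursor 8 is an (S)-2-methyl-5-silyloxybenzofuranone bearing an (E)-α-methylpentenoate chain. Its stereocentre comes from a catalytic asymmetric Michael addition to acrolein, and its ester later links to β-cyclogeranyl phenyl sulfone.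

Key step: step 5

**Remarks on the chemistry**
- Check of the fixed structures: 8, 11 and 23 share the same spatial arrangement at C2. It is S throughout, with priorities O1 > C3 > chain CH2 > CH3. They also share the same E alkene, so no correction is needed beyond adding the (2S) descriptor to the names.
- Assumption: the quinidine-derived catalyst of step 3 is taken to give the (S)-aldehyde. The sense must be verified on 8, and the quinine-derived pseudo-enantiomer would be used without any other change if it proves opposite.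
- Handling: from 13 onward all operations stay at or below room temperature and away from light, because electrocyclic opening of a 2H-chromene would scramble C2.
- Steps 6 and 7 avoid enolate chemistry, so material formed by migration of C2 instead of the aryl carbon in step 5 would reach the same chromene 13 without loss of configuration.

**Step 1**
Reactants: 1 2',5'-dihydroxypropiophenone
Product: 2 1-[2-hydroxy-5-(triisopropylsilyloxy)phenyl]propan-1-one
Conditions: TIPSCl (1.05 equiv), imidazole, CH2Cl2, 0 °C → rt
Reagents that add atoms: triisopropylsilyl chloride, CC(C)[Si](Cl)(C(C)C)C(C)C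
Why: Chemoselective O-silylation: the 2'-OH is locked in a hydrogen bond to the ketone and flanked by the acyl group, so the bulky chlorosilane should take only the free 5'-OH, which also shields the hydroquinone from oxidation by copper(II) in step 2.

**Step 2**
Reactants: 2 1-[2-hydroxy-5-(triisopropylsilyloxy)phenyl]propan-1-one
Product: 4 2-methyl-5-(triisopropylsilyloxy)benzofuran-3(2H)-one (racemic), via α-bromoketone 3 (not isolated)
Conditions: CuBr2 (2.1 equiv), EtOAc–CHCl3, reflux; filter, concentrate; K2CO3, MeCN, rt, argon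
Reagents that add atoms: copper(II) bromide, Br[Cu]Br (gives the bromine of 3, which is lost again on the way to 4)
Why: Heterogeneous α-bromination of an aryl ketone with CuBr2, which acts on the enolisable CH2 and spares phenolic rings, followed by intramolecular Williamson etherification (5-exo-tet) of the phenoxide; C2 forms racemic and stays enolisable, which is all that step 3 requires.

**Step 3**
Reactants: 4 2-methyl-5-(triisopropylsilyloxy)benzofuran-3(2H)-one; 5 acrolein
Product: 6 3-[(2S)-2-methyl-3-oxo-5-(triisopropylsilyloxy)-2,3-dihydrobenzofuran-2-yl]propanal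
Conditions: 5 (3 equiv, freshly distilled), 9-O-(phenanthren-9-yl)cupreidine (quinidine skeleton, free 6'-OH, 10 mol %), CH2Cl2, −25 °C, argon
Reagents that add atoms: acrolein (5), C=CC=O
Why: Bifunctional Brønsted-base/hydrogen-bond organocatalytic Michael addition, a type established for 2-substituted benzofuran-3(2H)-ones and, with this catalyst family, for acrolein as acceptor: the quinuclidine nitrogen holds the planar aromatic benzofuran-3-olate as an ion pair, the 6'-OH binds the acrolein carbonyl and the phenanthryl ether covers one enolate face, so C–C bond formation on the open face should set the S quaternary C2.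

**Step 4**
Reactants: 6 3-[(2S)-2-methyl-3-oxo-5-(triisopropylsilyloxy)-2,3-dihydrobenzofuran-2-yl]propanal; 7 ethyl 2-(triphenylphosphoranylidene)propanoate
Product: 8 ethyl (E)-2-methyl-5-[(2S)-2-methyl-3-oxo-5-(triisopropylsilyloxy)-2,3-dihydrobenzofuran-2-yl]pent-2-enoate
Conditions: 7 (1.2 equiv), CH2Cl2, rt
Reagents that add atoms: ethyl 2-(triphenylphosphoranylidene)propanoate (7), CCOC(=O)C(C)=P(c1ccccc1)(c1ccccc1)c1ccccc1
Why: Wittig olefination with a stabilised, α-branched ylide, which is reliably E-selective with aliphatic aldehydes and does not touch the hindered, non-enolisable C3 ketone, so C2 is not at risk.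

**Step 5**
Reactants: 8 ethyl (E)-2-methyl-5-[(2S)-2-methyl-3-oxo-5-(triisopropylsilyloxy)-2,3-dihydrobenzofuran-2-yl]pent-2-enoate; 9 trimethylsilyldiazomethane
Product: 11 ethyl (E)-2-methyl-5-[(2S)-2-methyl-3-oxo-6-(triisopropylsilyloxy)chroman-2-yl]pent-2-enoate, via 4-trimethylsilyl ketone 10 (not isolated)
Conditions: BF3·OEt2 (2 equiv), 9 (2 M in hexanes, 1.5 equiv, slow addition), CH2Cl2, −78 → −30 °C; aq NaHCO3; then 1 M HCl, THF, 0 °C
Reagents that add atoms: trimethylsilyldiazomethane (9), C[Si](C)(C)C=[N+]=[N-]
Why: Proposed new method: BF3 binds the C3 carbonyl oxygen, the most Lewis-basic site because O1 donates into it through C7a and C3a; the nucleophilic carbon of 9 adds to C3 (C3–C4 bond), and the aryl carbon C3a, held antiperiplanar to the diazonium group because the Me3Si group turns away from quaternary C2, shifts to the new carbon as N2 leaves (C4–C4a bond), giving 10, which acid protodesilylates to 11. The closest known reaction type is the Lewis-acid-promoted trimethylsilyldiazomethane homologation of cyclic ketones (Büchner–Curtius–Schlotterbeck/Tiffeneau–Demjanov manifold) as practised on indanones (to 2-tetralones) and isatins (to quinolinones); a benzofuran-3-one with a fully substituted C2 has not been put through it. The pyranone ring is closed by ring enlargement, a 1,2-shift that turns the five-membered ring into the six-membered one, not by an end-to-end cyclisation. No lasting stereocentre is made (C4 of 10 is lost on desilylation), and C2 keeps its S configuration because it is non-enolisable, is a bystander in aryl migration and would move with retention if it migrated instead, in which case steps 6 and 7 lead to the same chromene 13. The step needs mono-insertion, secured because the ketone of 10 sits between quaternary C2 and silylated C4 and should resist a second addition until work-up, and ketone-over-enoate selectivity, secured because the trisubstituted α-methyl enoate is a poor dipolarophile at these temperatures. The same electron-poor alkene is too weak a nucleophile for Prins or ene closure onto activated C3, which is why the ester is reduced only later.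

**Step 6**
Reactants: 11 ethyl (E)-2-methyl-5-[(2S)-2-methyl-3-oxo-6-(triisopropylsilyloxy)chroman-2-yl]pent-2-enoate
Product: 12 ethyl (E)-5-[(2S,3RS)-3-hydroxy-2-methyl-6-(triisopropylsilyloxy)chroman-2-yl]-2-methylpent-2-enoate
Conditions: NaBH4, MeOH–THF, 0 °C (11 used without storage)
Reagents that add atoms: none
Why: Borohydride 1,2-reduction: the unconjugated C3 ketone is reduced far faster than the trisubstituted enoate, and the new C3 carbinol centre, formed as an epimer mixture, is erased in step 7.

**Step 7**
Reactants: 12 ethyl (E)-5-[(2S,3RS)-3-hydroxy-2-methyl-6-(triisopropylsilyloxy)chroman-2-yl]-2-methylpent-2-enoate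
Product: 13 ethyl (E)-2-methyl-5-[(2S)-2-methyl-6-(triisopropylsilyloxy)-2H-chromen-2-yl]pent-2-enoate
Conditions: Martin sulfurane Ph2S[OC(CF3)2Ph]2 (1.5 equiv), CH2Cl2, 0 °C → rt, dark
Reagents that add atoms: none
Why: Dehydration with Martin sulfurane: the alkoxysulfurane leaves in an E2-type process at or below room temperature, the only β-hydrogens are the benzylic ones on C4 because C2 is quaternary, and the absence of a free cation rules out a 1,2-shift from C2.

**Step 8**
Reactants: 13 ethyl (E)-2-methyl-5-[(2S)-2-methyl-6-(triisopropylsilyloxy)-2H-chromen-2-yl]pent-2-enoate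
Product: 14 (E)-2-methyl-5-[(2S)-2-methyl-6-(triisopropylsilyloxy)-2H-chromen-2-yl]pent-2-en-1-ol
Conditions: DIBAL-H (2.5 equiv), CH2Cl2, −78 °C; Rochelle salt
Reagents that add atoms: none
Why: DIBAL-H 1,2-reduction of an α,β-unsaturated ester to the allylic alcohol, which leaves the alkene geometry, the chromene and the aryl silyl ether unchanged at −78 °C.

**Step 9**
Reactants: 14 (E)-2-methyl-5-[(2S)-2-methyl-6-(triisopropylsilyloxy)-2H-chromen-2-yl]pent-2-en-1-ol
Product: 15 {[(2S)-2-[(E)-5-bromo-4-methylpent-3-enyl]-2-methyl-2H-chromen-6-yl]oxy}triisopropylsilane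
Conditions: CBr4, PPh3, CH2Cl2, −20 → 0 °C; used at once
Reagents that add atoms: carbon tetrabromide, BrC(Br)(Br)Br
Why: Appel bromination, an SN2 displacement of the oxyphosphonium group under neutral conditions, which should keep the E geometry and avoid both allylic transposition and acid contact with the chromene.

**Step 10**
Reactants: 16 β-cyclocitral
Product: 17 β-cyclogeraniol, (2,6,6-trimethylcyclohex-1-enyl)methanol
Conditions: NaBH4, MeOH, 0 °C
Reagents that add atoms: none
Why: Borohydride 1,2-reduction of a hindered enal whose tetrasubstituted β-carbon is closed to conjugate hydride attack.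

**Step 11**
Reactants: 17 β-cyclogeraniol
Product: 19 β-cyclogeranyl phenyl sulfone, via β-cyclogeranyl bromide 18 (not isolated)
Conditions: PBr3 (0.4 equiv), cat. pyridine, Et2O, 0 °C; cold aqueous wash; PhSO2Na, DMF, rt
Reagents that add atoms: phosphorus tribromide, BrP(Br)Br (bromine of 18 only); sodium benzenesulfinate, [Na+].[O-]S(=O)c1ccccc1
Why: Bromination of the allylic alcohol with PBr3 followed by SN2 S-alkylation of the ambident sulfinate in a dipolar aprotic solvent; the labile bromide is used at once and attack at the primary carbon keeps the ring alkene tetrasubstituted.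

**Step 12**
Reactants: 19 β-cyclogeranyl phenyl sulfone; 15 {[(2S)-2-[(E)-5-bromo-4-methylpent-3-enyl]-2-methyl-2H-chromen-6-yl]oxy}triisopropylsilane
Product: 21 triisopropyl{[(2S)-2-methyl-2-[(E)-4-methyl-6-(phenylsulfonyl)-6-(2,6,6-trimethylcyclohex-1-enyl)hex-3-enyl]-2H-chromen-6-yl]oxy}silane (epimers at the sulfonyl carbon), via lithiated sulfone 20 (not isolated)
Conditions: 19 (1.3 equiv), n-BuLi (1.25 equiv), THF–DMPU, −78 °C; then 15, −78 → −20 °C
Reagents that add atoms: n-butyllithium, [Li]CCCC (lithium of 20 only)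
Why: Alkylation of a sulfone-stabilised allylic carbanion with a primary allylic bromide (SN2 at the α-carbon of the sulfone), a standard terpenoid coupling; the new sulfonyl-bearing centre forms without control and is removed in step 13.

**Step 13**
Reactants: 21 triisopropyl{[(2S)-2-methyl-2-[(E)-4-methyl-6-(phenylsulfonyl)-6-(2,6,6-trimethylcyclohex-1-enyl)hex-3-enyl]-2H-chromen-6-yl]oxy}silane
Product: 22 triisopropyl{[(2S)-2-methyl-2-[(E)-4-methyl-6-(2,6,6-trimethylcyclohex-1-enyl)hex-3-enyl]-2H-chromen-6-yl]oxy}silane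
Conditions: 6% Na(Hg), Na2HPO4, MeOH–THF, −20 → 0 °C, dark
Reagents that add atoms: none
Why: Reductive desulfonylation by electron transfer: the phenylsulfonyl group accepts electrons well before the alkoxystyrene unit of the chromene, the allyl anion should be protonated at its less hindered secondary terminus so that the ring alkene stays tetrasubstituted, and the phosphate buffer keeps methoxide away from the silyl ether.

**Step 14**
Reactants: 22 triisopropyl{[(2S)-2-methyl-2-[(E)-4-methyl-6-(2,6,6-trimethylcyclohex-1-enyl)hex-3-enyl]-2H-chromen-6-yl]oxy}silane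
Product: 23 (2S)-2-methyl-2-[(E)-4-methyl-6-(2,6,6-trimethylcyclohex-1-enyl)hex-3-enyl]-2H-chromen-6-ol (target)
Conditions: TBAF, AcOH (1:1), THF, 0 °C, argon, dark
Reagents that add atoms: none
Why: Fluoride-induced cleavage of an aryl silyl ether, driven by the Si–F bond and buffered with acetic acid so that the oxidation-prone phenoxide is protonated at once; nothing else in the molecule responds to fluoride.

**Compound list**
1 | 2',5'-dihydroxypropiophenone | CCC(=O)c1cc(O)ccc1O | starting material
2 | 1-[2-hydroxy-5-(triisopropylsilyloxy)phenyl]propan-1-one | CCC(=O)c1cc(O[Si](C(C)C)(C(C)C)C(C)C)ccc1O | intermediate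
3 | 2-bromo-1-[2-hydroxy-5-(triisopropylsilyloxy)phenyl]propan-1-one (racemic, not isolated) | CC(Br)C(=O)c1cc(O[Si](C(C)C)(C(C)C)C(C)C)ccc1O | intermediate
4 | 2-methyl-5-(triisopropylsilyloxy)benzofuran-3(2H)-one (racemic) | CC1Oc2ccc(O[Si](C(C)C)(C(C)C)C(C)C)cc2C1=O | intermediate
5 | acrolein | C=CC=O | starting material
6 | 3-[(2S)-2-methyl-3-oxo-5-(triisopropylsilyloxy)-2,3-dihydrobenzofuran-2-yl]propanal | O=C1c2cc(O[Si](C(C)C)(C(C)C)C(C)C)ccc2O[C@@]1(C)CCC=O | intermediate
7 | ethyl 2-(triphenylphosphoranylidene)propanoate | CCOC(=O)C(C)=P(c1ccccc1)(c1ccccc1)c1ccccc1 | starting material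
8 | ethyl (E)-2-methyl-5-[(2S)-2-methyl-3-oxo-5-(triisopropylsilyloxy)-2,3-dihydrobenzofuran-2-yl]pent-2-enoate | O=C1c2cc(O[Si](C(C)C)(C(C)C)C(C)C)ccc2O[C@@]1(C)CC/C=C(\C)C(=O)OCC | intermediate
9 | trimethylsilyldiazomethane | C[Si](C)(C)C=[N+]=[N-] | starting material
10 | ethyl (E)-2-methyl-5-[(2S)-2-methyl-3-oxo-6-(triisopropylsilyloxy)-4-(trimethylsilyl)chroman-2-yl]pent-2-enoate (C4 epimers, not isolated) | O=C1C([Si](C)(C)C)c2cc(O[Si](C(C)C)(C(C)C)C(C)C)ccc2O[C@@]1(C)CC/C=C(\C)C(=O)OCC | intermediate
11 | ethyl (E)-2-methyl-5-[(2S)-2-methyl-3-oxo-6-(triisopropylsilyloxy)chroman-2-yl]pent-2-enoate | O=C1Cc2cc(O[Si](C(C)C)(C(C)C)C(C)C)ccc2O[C@@]1(C)CC/C=C(\C)C(=O)OCC | intermediate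
12 | ethyl (E)-5-[(2S,3RS)-3-hydroxy-2-methyl-6-(triisopropylsilyloxy)chroman-2-yl]-2-methylpent-2-enoate | OC1Cc2cc(O[Si](C(C)C)(C(C)C)C(C)C)ccc2O[C@@]1(C)CC/C=C(\C)C(=O)OCC | intermediate
13 | ethyl (E)-2-methyl-5-[(2S)-2-methyl-6-(triisopropylsilyloxy)-2H-chromen-2-yl]pent-2-enoate | CCOC(=O)/C(C)=C/CC[C@@]1(C)C=Cc2cc(O[Si](C(C)C)(C(C)C)C(C)C)ccc2O1 | intermediate
14 | (E)-2-methyl-5-[(2S)-2-methyl-6-(triisopropylsilyloxy)-2H-chromen-2-yl]pent-2-en-1-ol | OC/C(C)=C/CC[C@@]1(C)C=Cc2cc(O[Si](C(C)C)(C(C)C)C(C)C)ccc2O1 | intermediate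
15 | {[(2S)-2-[(E)-5-bromo-4-methylpent-3-enyl]-2-methyl-2H-chromen-6-yl]oxy}triisopropylsilane | BrC/C(C)=C/CC[C@@]1(C)C=Cc2cc(O[Si](C(C)C)(C(C)C)C(C)C)ccc2O1 | intermediate
16 | β-cyclocitral | CC1=C(C=O)C(C)(C)CCC1 | starting material
17 | β-cyclogeraniol | CC1=C(CO)C(C)(C)CCC1 | intermediate
18 | β-cyclogeranyl bromide, 2-(bromomethyl)-1,3,3-trimethylcyclohexene (not isolated) | CC1=C(CBr)C(C)(C)CCC1 | intermediate
19 | β-cyclogeranyl phenyl sulfone | CC1=C(CS(=O)(=O)c2ccccc2)C(C)(C)CCC1 | intermediate
20 | α-lithio-β-cyclogeranyl phenyl sulfone (not isolated) | CC1=C(C([Li])S(=O)(=O)c2ccccc2)C(C)(C)CCC1 | intermediate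
21 | triisopropyl{[(2S)-2-methyl-2-[(E)-4-methyl-6-(phenylsulfonyl)-6-(2,6,6-trimethylcyclohex-1-enyl)hex-3-enyl]-2H-chromen-6-yl]oxy}silane (epimers at the sulfonyl carbon) | CC1=C(C(C/C(C)=C/CC[C@@]2(C)C=Cc3cc(O[Si](C(C)C)(C(C)C)C(C)C)ccc3O2)S(=O)(=O)c2ccccc2)C(C)(C)CCC1 | intermediate
22 | triisopropyl{[(2S)-2-methyl-2-[(E)-4-methyl-6-(2,6,6-trimethylcyclohex-1-enyl)hex-3-enyl]-2H-chromen-6-yl]oxy}silane | CC1=C(CC/C(C)=C/CC[C@@]2(C)C=Cc3cc(O[Si](C(C)C)(C(C)C)C(C)C)ccc3O2)C(C)(C)CCC1 | intermediate
23 | (2S)-2-methyl-2-[(E)-4-methyl-6-(2,6,6-trimethylcyclohex-1-enyl)hex-3-enyl]-2H-chromen-6-ol | CC1=C(CC/C(C)=C/CC[C@@]2(C)C=Cc3cc(O)ccc3O2)C(C)(C)CCC1 | target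

**Step count.** Total steps: 14. Longest linear sequence: 12 (steps 1–9 and 12–14).

**Steps most likely to fail**

1. **Step 5.** The C3 carbonyl is shielded by C2 and electronically damped by O1, so addition of the diazoalkane may be slow. Three processes could then overtake it: Lewis-acid-induced decay of the reagent, closure of the adduct to an epoxide, and dipolar cycloaddition at the enoate.
 The fallback sets out from 8 and returns at 11. Takai–Lombardo methylenation (Zn, CH2Br2, TiCl4, THF–CH2Cl2, 0 °C → rt) spares esters. It should give ethyl (E)-2-methyl-5-[(2S)-2-methyl-3-methylidene-5-(triisopropylsilyloxy)-2,3-dihydrobenzofuran-2-yl]pent-2-enoate F1, whose exocyclic alkene cannot move into the ring because C2 is quaternary.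
 Oxidative ring expansion with PhI(OH)OTs in 95% MeOH, followed by brief aqueous acid, is known for 1-methyleneindanes and related benzo-fused exocyclic alkenes. Iodine(III) adds to the terminal CH2, and a 1,2-aryl shift with loss of iodobenzene places that carbon between C3 and the arene. The electron-poor enoate is not attacked, and the product is 11.

2. **Step 3.** Facial selectivity may be poor because the enolate offers the catalyst only one binding point. Enolisation by a tertiary amine may also be slow, and acrolein may polymerise.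
 The fallback sets out from 4 and returns at 6. O-acylation (NaHMDS, allyl chloroformate, THF, −78 °C) should give allyl 2-methyl-5-(triisopropylsilyloxy)benzofuran-3-yl carbonate F2.
 Palladium-catalysed decarboxylative asymmetric allylic alkylation follows (Pd2(dba)3, C2-symmetric DACH-phenyl bis(diphenylphosphinobenzamide) ligand, toluene, rt). Both ligand antipodes are commercial. This should give (2S)-2-allyl-2-methyl-5-(triisopropylsilyloxy)benzofuran-3(2H)-one F3.
 Hydroboration with 9-BBN gives (2S)-2-[3-(9-borabicyclo[3.3.1]nonan-9-yl)propyl]-2-methyl-5-(triisopropylsilyloxy)benzofuran-3(2H)-one F4. Without isolation, NaBO3 oxidises it to (2S)-2-(3-hydroxypropyl)-2-methyl-5-(triisopropylsilyloxy)benzofuran-3(2H)-one F5.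
 Dess–Martin oxidation then leads to 6. Any over-reduction at C3 during hydroboration is repaired in the same oxidation.

3. **Step 13.** The allyl anion may be protonated at its ring terminus, which would shift the double bond out of the tetrasubstituted position. Electron transfer to the chromene could also cleave the allylic C2–O1 bond.
 The fallback sets out from 14, returns at 22 and uses no sulfone. MnO2 oxidation should give (E)-2-methyl-5-[(2S)-2-methyl-6-(triisopropylsilyloxy)-2H-chromen-2-yl]pent-2-enal F6. Wittig methylenation (Ph3P=CH2, THF, −78 → 0 °C) should then give triisopropyl{[(2S)-2-methyl-2-[(E)-4-methylhexa-3,5-dienyl]-2H-chromen-6-yl]oxy}silane F7.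
 9-BBN adds selectively to the monosubstituted terminal alkene to give {[(2S)-2-[(E)-6-(9-borabicyclo[3.3.1]nonan-9-yl)-4-methylhex-3-enyl]-2-methyl-2H-chromen-6-yl]oxy}triisopropylsilane F8.
 This borane is coupled in the same flask by B-alkyl Suzuki–Miyaura reaction (PdCl2(dppf), AsPh3, Cs2CO3, DMF–THF–H2O, 40 °C). The partner is 2,6,6-trimethylcyclohex-1-enyl trifluoromethanesulfonate F9, made from commercial 2,2,6-trimethylcyclohexanone (LDA, PhNTf2). The product is 22.

**Further compounds**
F1 | step 5 | ethyl (E)-2-methyl-5-[(2S)-2-methyl-3-methylidene-5-(triisopropylsilyloxy)-2,3-dihydrobenzofuran-2-yl]pent-2-enoate | C=C1c2cc(O[Si](C(C)C)(C(C)C)C(C)C)ccc2O[C@@]1(C)CC/C=C(\C)C(=O)OCC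
F2 | step 3 | allyl 2-methyl-5-(triisopropylsilyloxy)benzofuran-3-yl carbonate | C=CCOC(=O)Oc1c(C)oc2ccc(O[Si](C(C)C)(C(C)C)C(C)C)cc12
F3 | step 3 | (2S)-2-allyl-2-methyl-5-(triisopropylsilyloxy)benzofuran-3(2H)-one | O=C1c2cc(O[Si](C(C)C)(C(C)C)C(C)C)ccc2O[C@@]1(C)CC=C
F4 | step 3 | (2S)-2-[3-(9-borabicyclo[3.3.1]nonan-9-yl)propyl]-2-methyl-5-(triisopropylsilyloxy)benzofuran-3(2H)-one | O=C1c2cc(O[Si](C(C)C)(C(C)C)C(C)C)ccc2O[C@@]1(C)CCCB1C2CCCC1CCC2
F5 | step 3 | (2S)-2-(3-hydroxypropyl)-2-methyl-5-(triisopropylsilyloxy)benzofuran-3(2H)-one | O=C1c2cc(O[Si](C(C)C)(C(C)C)C(C)C)ccc2O[C@@]1(C)CCCO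
F6 | step 13 | (E)-2-methyl-5-[(2S)-2-methyl-6-(triisopropylsilyloxy)-2H-chromen-2-yl]pent-2-enal | O=C/C(C)=C/CC[C@@]1(C)C=Cc2cc(O[Si](C(C)C)(C(C)C)C(C)C)ccc2O1
F7 | step 13 | triisopropyl{[(2S)-2-methyl-2-[(E)-4-methylhexa-3,5-dienyl]-2H-chromen-6-yl]oxy}silane | C=C/C(C)=C/CC[C@@]1(C)C=Cc2cc(O[Si](C(C)C)(C(C)C)C(C)C)ccc2O1
F8 | step 13 | {[(2S)-2-[(E)-6-(9-borabicyclo[3.3.1]nonan-9-yl)-4-methylhex-3-enyl]-2-methyl-2H-chromen-6-yl]oxy}triisopropylsilane | C1CCC2CCCC1B2CC/C(C)=C/CC[C@@]1(C)C=Cc2cc(O[Si](C(C)C)(C(C)C)C(C)C)ccc2O1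
F9 | step 13 | 2,6,6-trimethylcyclohex-1-enyl trifluoromethanesulfonate | CC1=C(OS(=O)(=O)C(F)(F)F)C(C)(C)CCC1
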